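**Retrosynthetic overview**
1. C6–C7 is cut last: a lithiated C7 phenyl sulfone (C7–C15, carrying C8 and the E,E-diene) is alkylated by a (Z)-allylic bromide (C1–C6) and the sulfone is then removed.
2. The C1–C6 bromide comes from bromosilane opening of a 4-methyl-3,6-dihydro-2H-pyran-2-carboxylate, made by a Brønsted-acid-catalysed asymmetric oxa-Diels–Alder of methyl glyoxylate with isoprene (sets C2, fixes 4Z inside the ring).
3. C10–C11 is cut by Pd coupling of a C7–C10 (E)-vinyl iodide with the (E)-alkenylalane from methylalumination of 3-(pent-4-ynyl)furan (sets 11E and the C12 methyl).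
4. C8 is set by photo-organocatalytic enamine α-(phenylsulfonyl)methylation of propanal; C9=C10 comes from a Takai iodo-olefination.
5. Rings: the furan is bought intact (3-bromofuran); the only ring formed is the temporary dihydropyran (step 1), opened again in step 2.

Assumption: methyl glyoxylate is used as the freshly cracked monomer from its commercial hemiacetal or polymer form.

**Step 1**
Reactants: 1 methyl glyoxylate; 2 isoprene
Product: 3 methyl (2R)-4-methyl-3,6-dihydro-2H-pyran-2-carboxylate
Conditions: chiral IDPi Brønsted acid (2 mol %, enantiomer giving 2R), isoprene (5 equiv), methylcyclohexane–CH2Cl2, 5 Å MS, −40 °C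
Reagents that add atoms: none
Why: Proposed new method: a confined imidodiphosphorimidate acid should activate the formyl group of the glyoxylate inside its chiral pocket and steer a concerted but highly asynchronous oxa-Diels–Alder in which C–C bond formation to the CH2 terminus next to the methyl-bearing carbon of isoprene runs ahead (tertiary allyl-cation character, hence the 4-methyl regioisomer) while the chiral counter-anion shields one aldehyde face (setting C2) and closes the C–O bond before proton loss to the ene product; the closest known reactions are the confined-acid-catalysed hetero-Diels–Alder of aromatic and aliphatic aldehydes with isoprene and 2,3-dimethylbutadiene and the Cu-bisoxazoline glyoxylate hetero-Diels–Alder.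

**Step 2**
Reactants: 3 methyl (2R)-4-methyl-3,6-dihydro-2H-pyran-2-carboxylate
Product: 4 methyl (2R,4Z)-6-bromo-4-methyl-2-[(trimethylsilyl)oxy]hex-4-enoate
Conditions: TMSBr (1.5 equiv), CH2Cl2, 0 °C → rt; evaporate, use crude
Reagents that add atoms: bromotrimethylsilane, C[Si](C)(C)Br
Why: Silyl-halide ether cleavage: TMSBr silylates the ring oxygen and bromide opens the oxonium ion by SN2 at the primary allylic C6 rather than at the ester-deactivated C2, so the ring-imposed 4Z geometry and the C2 centre are carried over and the alcohol emerges already TMS-protected.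

**Step 3**
Reactants: 5 propanal; 6 iodomethyl phenyl sulfone
Product: 7 (2R)-2-methyl-3-(phenylsulfonyl)propanal
Conditions: (R)-diarylprolinol TMS ether [Ar = 3,5-(CF3)2C6H3] (20 mol %), 2,6-lutidine (1 equiv), 5 (3 equiv), hν (365 nm LED), MTBE, −10 °C; crude aldehyde taken on cold
Reagents that add atoms: none
Why: Photo-organocatalytic enamine α-alkylation: the photoexcited enamine reduces the iodide by SET and the resulting (phenylsulfonyl)methyl radical adds in a chain process to the open Re face of the ground-state E-enamine (Si face blocked by the diaryl(silyloxy)methyl group of the (R)-catalyst), setting C8 as 2R in 7.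

**Step 4**
Reactants: 7 (2R)-2-methyl-3-(phenylsulfonyl)propanal
Product: 8 {[(2R,3E)-4-iodo-2-methylbut-3-en-1-yl]sulfonyl}benzene
Conditions: CrCl2 (6 equiv), CHI3 (2 equiv), THF–dioxane, 0 °C → rt
Reagents that add atoms: iodoform, IC(I)I
Why: Takai olefination: the gem-dichromium carbenoid adds to the aldehyde and eliminates to the E-vinyl iodide under non-basic conditions, so the α-stereocentre is not epimerised and the β-sulfone is not eliminated.

**Step 5**
Reactants: 9 3-bromofuran; 10 (5-chloropent-1-yn-1-yl)trimethylsilane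
Product: 12 [5-(furan-3-yl)pent-1-yn-1-yl]trimethylsilane, via Grignard reagent 11 (not isolated)
Conditions: 10, Mg, THF, 50 °C; then 9, NiCl2(dppp) (3 mol %), 0 °C → rt
Reagents that add atoms: none
Why: Kumada coupling of the primary alkyl Grignard reagent with 3-bromofuran gives the 3-alkylfuran directly, the silyl cap keeping the alkyne inert to the Grignard reagent.

**Step 6**
Reactants: 12 [5-(furan-3-yl)pent-1-yn-1-yl]trimethylsilane
Product: 13 3-(pent-4-yn-1-yl)furan
Conditions: K2CO3 (0.2 equiv), MeOH, rt
Reagents that add atoms: none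
Why: Base-catalysed protodesilylation of the alkynylsilane frees the terminal alkyne needed for carbometalation.

**Step 7**
Reactants: 13 3-(pent-4-yn-1-yl)furan; 8 {[(2R,3E)-4-iodo-2-methylbut-3-en-1-yl]sulfonyl}benzene
Product: 15 {[(2R,3E,5E)-9-(furan-3-yl)-2,6-dimethylnona-3,5-dien-1-yl]sulfonyl}benzene, via alkenylalane 14 (not isolated)
Conditions: AlMe3 (2 equiv), Cp2ZrCl2 (25 mol %), CH2Cl2, 0 °C → rt; strip excess AlMe3; then 8, Pd(PPh3)4 (5 mol %), ZnCl2 (0.5 equiv), THF, rt
Reagents that add atoms: trimethylaluminium, C[Al](C)C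
Why: Negishi Zr-catalysed syn-methylalumination places methyl on the internal alkyne carbon and gives the (E)-alkenylalane, and Pd/Zn cross-coupling with the vinyl iodide proceeds with retention on both partners to give the E,E-diene.

**Step 8**
Reactants: 15 {[(2R,3E,5E)-9-(furan-3-yl)-2,6-dimethylnona-3,5-dien-1-yl]sulfonyl}benzene; 4 methyl (2R,4Z)-6-bromo-4-methyl-2-[(trimethylsilyl)oxy]hex-4-enoate
Product: 18 methyl (2R,4Z,8R,9E,11E)-15-(furan-3-yl)-2-hydroxy-4,8,12-trimethyl-7-(phenylsulfonyl)pentadeca-4,9,11-trienoate (7-epimers), via lithiated sulfone 16 (not isolated), via silyl ether 17 (not isolated)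
Conditions: n-BuLi (1.0 equiv), THF, −78 °C; then 4 (1.2 equiv), −78 °C; aq. citric acid/MeOH work-up
Reagents that add atoms: none
Why: Sulfone carbanion alkylation (Julia-type terpenoid coupling): the α-sulfonyl carbanion displaces the primary allylic bromide by SN2 at −78 °C faster than it attacks the silyloxy-flanked ester, the 4Z olefin is retained, the new C7 centre is irrelevant because it is erased in step 9, and the TMS ether falls off on mild acidic work-up.

**Step 9**
Reactants: 18 methyl (2R,4Z,8R,9E,11E)-15-(furan-3-yl)-2-hydroxy-4,8,12-trimethyl-7-(phenylsulfonyl)pentadeca-4,9,11-trienoate (7-epimers)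
Product: 19 methyl (2R,4Z,8S,9E,11E)-15-(furan-3-yl)-2-hydroxy-4,8,12-trimethylpentadeca-4,9,11-trienoate
Conditions: 5% Na/Hg, Na2HPO4, MeOH–THF, −20 °C
Reagents that add atoms: none
Why: Reductive desulfonylation by electron transfer cleaves the non-allylic alkyl C–S bond and protonates C7 to CH2 without touching the diene, furan, hydroxy ester or either stereocentre (C8 changes descriptor from R to S only through CIP priorities).

**Compound list**
1 | methyl glyoxylate | COC(=O)C=O | starting material
2 | isoprene | C=CC(C)=C | starting material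
3 | methyl (2R)-4-methyl-3,6-dihydro-2H-pyran-2-carboxylate | COC(=O)[C@H]1CC(C)=CCO1 | intermediate
4 | methyl (2R,4Z)-6-bromo-4-methyl-2-[(trimethylsilyl)oxy]hex-4-enoate | COC(=O)[C@H](O[Si](C)(C)C)C/C(C)=C\CBr | intermediate
5 | propanal | CCC=O | starting material
6 | iodomethyl phenyl sulfone | O=S(=O)(CI)c1ccccc1 | starting material
7 | (2R)-2-methyl-3-(phenylsulfonyl)propanal | O=C[C@@H](C)CS(=O)(=O)c1ccccc1 | intermediate
8 | {[(2R,3E)-4-iodo-2-methylbut-3-en-1-yl]sulfonyl}benzene | I/C=C/[C@@H](C)CS(=O)(=O)c1ccccc1 | intermediate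
9 | 3-bromofuran | Brc1ccoc1 | starting material
10 | (5-chloropent-1-yn-1-yl)trimethylsilane | C[Si](C)(C)C#CCCCCl | starting material
11 | [5-(trimethylsilyl)pent-4-yn-1-yl]magnesium chloride | C[Si](C)(C)C#CCCC[Mg]Cl | intermediate
12 | [5-(furan-3-yl)pent-1-yn-1-yl]trimethylsilane | C[Si](C)(C)C#CCCCc1ccoc1 | intermediate
13 | 3-(pent-4-yn-1-yl)furan | C#CCCCc1ccoc1 | intermediate
14 | [(1E)-5-(furan-3-yl)-2-methylpent-1-en-1-yl]dimethylalane | C[Al](C)/C=C(\C)CCCc1ccoc1 | intermediate
15 | {[(2R,3E,5E)-9-(furan-3-yl)-2,6-dimethylnona-3,5-dien-1-yl]sulfonyl}benzene | O=S(=O)(C[C@H](C)/C=C/C=C(\C)CCCc1ccoc1)c1ccccc1 | intermediate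
16 | [(2R,3E,5E)-9-(furan-3-yl)-2,6-dimethyl-1-(phenylsulfonyl)nona-3,5-dien-1-yl]lithium | [Li]C([C@H](C)/C=C/C=C(\C)CCCc1ccoc1)S(=O)(=O)c1ccccc1 | intermediate
17 | methyl (2R,4Z,8R,9E,11E)-15-(furan-3-yl)-4,8,12-trimethyl-7-(phenylsulfonyl)-2-[(trimethylsilyl)oxy]pentadeca-4,9,11-trienoate (7-epimers) | COC(=O)[C@H](O[Si](C)(C)C)C/C(C)=C\CC([C@H](C)/C=C/C=C(\C)CCCc1ccoc1)S(=O)(=O)c1ccccc1 | intermediate
18 | methyl (2R,4Z,8R,9E,11E)-15-(furan-3-yl)-2-hydroxy-4,8,12-trimethyl-7-(phenylsulfonyl)pentadeca-4,9,11-trienoate (7-epimers) | COC(=O)[C@H](O)C/C(C)=C\CC([C@H](C)/C=C/C=C(\C)CCCc1ccoc1)S(=O)(=O)c1ccccc1 | intermediate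
19 | methyl (2R,4Z,8S,9E,11E)-15-(furan-3-yl)-2-hydroxy-4,8,12-trimethylpentadeca-4,9,11-trienoate | COC(=O)[C@H](O)C/C(C)=C\CC[C@H](C)/C=C/C=C(\C)CCCc1ccoc1 | target

**Totals**
Total steps: 9. Longest linear sequence: 5 steps (steps 5, 6, 7, 8, 9 from 3-bromofuran; equally steps 3, 4, 7, 8, 9 from propanal).

**Steps most likely to fail, with fallbacks**

The first risk is step 1, the new reaction. The glyoxylate may give the carbonyl-ene product with isoprene instead of the cycloadduct, isoprene may oligomerise under the strong acid, or the enantioselectivity may be low. The fallback uses known chemistry, sets out from 1 and comes back at 3. A Ti–(R)-BINOL-catalysed glyoxylate-ene reaction of 1 with isobutene gives methyl (2R)-2-hydroxy-4-methylpent-4-enoate F1. O-Allylation with allyl bromide and Ag2O gives methyl (2R)-4-methyl-2-(prop-2-en-1-yloxy)pent-4-enoate F2. Ring-closing metathesis with a second-generation Ru carbene closes the trisubstituted ring olefin and returns 3.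

The second risk is step 2. The ester-flanked ether oxygen may be silylated too slowly, free bromide may scramble the allylic bromide (4Z to 4E via the tertiary isomer), or some cleavage may occur at C2. The fallback sets out from 3 and comes back at 18. Acylative ring opening with acetyl bromide and catalytic ZnBr2 at 0 °C gives the stable, chromatographable methyl (2R,4Z)-2-(acetyloxy)-6-bromo-4-methylhex-4-enoate F3, whose Z:E ratio can be checked before the union. Inverse addition of lithiated sulfone 16 to F3 at −78 °C gives methyl (2R,4Z,8R,9E,11E)-2-(acetyloxy)-15-(furan-3-yl)-4,8,12-trimethyl-7-(phenylsulfonyl)pentadeca-4,9,11-trienoate F4. Brief K2CO3/MeOH methanolysis removes the acetate and returns 18.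

The third risk is step 3. Propanal is volatile and prone to self-aldol, the ee of this radical alkylation is typically only in the high 80s to low 90s, and aldehyde 7 can racemise or lose sulfinate on handling. Any erosion would surface later as an inseparable 2,8-diastereomer. The fallback sets out from 5 and comes back at 8. Enamine-catalysed α-hydroxymethylation of 5 with aqueous formaldehyde and (R)-diphenylprolinol TMS ether gives (2S)-3-hydroxy-2-methylpropanal F5. Takai olefination of F5 gives (2R,3E)-4-iodo-2-methylbut-3-en-1-ol F6, a well-characterised compound whose ee can be checked. Diphenyl disulfide and tributylphosphine convert F6 into {[(2R,3E)-4-iodo-2-methylbut-3-en-1-yl]sulfanyl}benzene F7. Molybdate/H2O2 oxidation of F7 returns 8.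

**Further compounds**
F1 | step 1 | methyl (2R)-2-hydroxy-4-methylpent-4-enoate | COC(=O)[C@H](O)CC(C)=C
F2 | step 1 | methyl (2R)-4-methyl-2-(prop-2-en-1-yloxy)pent-4-enoate | COC(=O)[C@H](OCC=C)CC(C)=C
F3 | step 2 | methyl (2R,4Z)-2-(acetyloxy)-6-bromo-4-methylhex-4-enoate | COC(=O)[C@H](OC(C)=O)C/C(C)=C\CBr
F4 | step 2 | methyl (2R,4Z,8R,9E,11E)-2-(acetyloxy)-15-(furan-3-yl)-4,8,12-trimethyl-7-(phenylsulfonyl)pentadeca-4,9,11-trienoate (7-epimers) | COC(=O)[C@H](OC(C)=O)C/C(C)=C\CC([C@H](C)/C=C/C=C(\C)CCCc1ccoc1)S(=O)(=O)c1ccccc1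
F5 | step 3 | (2S)-3-hydroxy-2-methylpropanal | O=C[C@@H](C)CO
F6 | step 3 | (2R,3E)-4-iodo-2-methylbut-3-en-1-ol | I/C=C/[C@@H](C)CO
F7 | step 3 | {[(2R,3E)-4-iodo-2-methylbut-3-en-1-yl]sulfanyl}benzene | I/C=C/[C@@H](C)CSc1ccccc1
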